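The route rests on cutting the dihydrofuran ring at C3–C3a and O1–C7a (benzofuranone numbering). The feature exploited is that C3a and C7a of the six-membered ring are the central carbon and one carbonyl carbon of symmetrical cyclohexane-1,3-dione, while O1, C2, C3 and the side-chain carbinol C1' form a glycerol-type unit. In one operation the dione enolate opens a terminal epoxide at CH2 and the released C2 oxygen condenses with a carbonyl, fusing the furan ring while the C2–O bond stays intact. The precursor is an (S)-oxirane derived from (S)-glycerate, flanked by a silylated tertiary carbinol that carries methyl and the C11 dienyl chain.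

Key step: step 14

Assumption (remark on the chemistry): the (+)-(2R,8aS) antipode of the camphor-derived oxaziridine is taken to be the one that delivers oxygen to the enolate face giving 5R; if the opposite sense is found, its mirror-image reagent is used with no other change.

Step 1
Reactants: 1 methyl (S)-2,2-dimethyl-1,3-dioxolane-4-carboxylate
Product: 2 (S)-N-methoxy-N,2,2-trimethyl-1,3-dioxolane-4-carboxamide
Conditions: MeNH(OMe)·HCl, i-PrMgCl, THF, −20 °C
Reagents that add atoms: N,O-dimethylhydroxylamine hydrochloride, CNOC.Cl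
Why: Weinreb amide formation, in which the chloromagnesium amide made in the flask acylates on the ester at a temperature too low for enolisation of the alpha-alkoxy stereocentre.

Step 2
Reactants: 2 (S)-N-methoxy-N,2,2-trimethyl-1,3-dioxolane-4-carboxamide
Product: 3 (S)-1-(2,2-dimethyl-1,3-dioxolan-4-yl)ethan-1-one
Conditions: MeMgBr, THF, −78 to 0 °C
Reagents that add atoms: methylmagnesium bromide, C[Mg]Br
Why: Weinreb ketone synthesis, in which the magnesium-chelated tetrahedral adduct persists until work-up so that only one methyl group adds and the alpha stereocentre is untouched.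

Step 3
Reactants: 4 geranyl acetate
Product: 5 (2E,6E)-8-hydroxy-3,7-dimethylocta-2,6-dien-1-yl acetate
Conditions: SeO2 (cat.), t-BuOOH, salicylic acid (cat.), CH2Cl2, rt
Reagents that add atoms: selenium dioxide, O=[Se]=O; tert-butyl hydroperoxide, CC(C)(C)OO (terminal oxygen source)
Why: Riley allylic oxidation (ene reaction, then [2,3]-sigmatropic shift) should attack the more electron-rich distal olefin at the methyl group trans to the chain and so give the E allylic alcohol.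

Step 4
Reactants: 5 (2E,6E)-8-hydroxy-3,7-dimethylocta-2,6-dien-1-yl acetate
Product: 6 (2E,6E)-8-[(tert-butyldiphenylsilyl)oxy]-3,7-dimethylocta-2,6-dien-1-yl acetate
Conditions: TBDPSCl, imidazole, CH2Cl2, 0 °C to rt
Reagents that add atoms: tert-butyl(chloro)diphenylsilane, CC(C)(C)[Si](Cl)(c1ccccc1)c1ccccc1
Why: Routine silylation of a primary alcohol with a group chosen to survive the later carbonate, organolithium and aqueous acid treatments.

Step 5
Reactants: 6 (2E,6E)-8-[(tert-butyldiphenylsilyl)oxy]-3,7-dimethylocta-2,6-dien-1-yl acetate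
Product: 7 (2E,6E)-8-[(tert-butyldiphenylsilyl)oxy]-3,7-dimethylocta-2,6-dien-1-ol
Conditions: K2CO3, MeOH, rt
Reagents that add atoms: none
Why: Base-catalysed transesterification removes the acetate while the hindered silyl ether is inert to carbonate in methanol.

Step 6
Reactants: 7 (2E,6E)-8-[(tert-butyldiphenylsilyl)oxy]-3,7-dimethylocta-2,6-dien-1-ol
Product: 8 (2E,6E)-8-[(tert-butyldiphenylsilyl)oxy]-3,7-dimethylocta-2,6-dienal
Conditions: MnO2, CH2Cl2, rt
Reagents that add atoms: none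
Why: Activated MnO2 oxidises allylic alcohols selectively to enals without isomerising the E olefin.

Step 7
Reactants: 8 (2E,6E)-8-[(tert-butyldiphenylsilyl)oxy]-3,7-dimethylocta-2,6-dienal
Product: 9 tert-butyl{[(2E,6E)-2,6-dimethylnona-2,6,8-trien-1-yl]oxy}diphenylsilane
Conditions: Ph3PCH3Br, n-BuLi, THF, 0 °C to rt
Reagents that add atoms: methyltriphenylphosphonium bromide, C[P+](c1ccccc1)(c1ccccc1)c1ccccc1.[Br-]
Why: Wittig methylenation of the enal with the non-stabilised ylide should give the terminal conjugated diene and leave both trisubstituted E olefins unchanged.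

Step 8
Reactants: 9 tert-butyl{[(2E,6E)-2,6-dimethylnona-2,6,8-trien-1-yl]oxy}diphenylsilane
Product: 11 (3E,7E)-9-[(tert-butyldiphenylsilyl)oxy]-4,8-dimethylnona-3,7-dien-1-ol, via B-alkyl-9-borabicyclononane 10 (not isolated)
Conditions: 9-BBN, THF, 0 °C to rt; then NaOH, H2O2, 0 °C
Reagents that add atoms: hydrogen peroxide, OO
Why: Brown hydroboration–oxidation with a bulky dialkylborane should add only to the monosubstituted terminal double bond, boron at the end carbon, which is the established way from such trienes to homoallylic alcohols.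

Step 9
Reactants: 11 (3E,7E)-9-[(tert-butyldiphenylsilyl)oxy]-4,8-dimethylnona-3,7-dien-1-ol
Product: 12 tert-butyl{[(2E,6E)-9-iodo-2,6-dimethylnona-2,6-dien-1-yl]oxy}diphenylsilane
Conditions: I2, PPh3, imidazole, CH2Cl2, 0 °C
Reagents that add atoms: iodine, [I][I]
Why: Appel-type iodination converts the primary alcohol to the iodide under buffered conditions that spare the olefins and the silyl ether.

Step 10
Reactants: 12 tert-butyl{[(2E,6E)-9-iodo-2,6-dimethylnona-2,6-dien-1-yl]oxy}diphenylsilane; 3 (S)-1-(2,2-dimethyl-1,3-dioxolan-4-yl)ethan-1-one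
Product: 15 (2S,5E,9E)-11-[(tert-butyldiphenylsilyl)oxy]-2-[(4S)-2,2-dimethyl-1,3-dioxolan-4-yl]-6,10-dimethylundeca-5,9-dien-2-ol, via homoallylic organolithium 13 (not isolated), via homoallylic organomagnesium bromide 14 (not isolated)
Conditions: t-BuLi (2.1 equiv), Et2O, −78 °C; MgBr2·OEt2, −78 to −20 °C; then 3, THF, −78 °C
Reagents that add atoms: none
Why: Iodine–lithium exchange and transmetalation give a homoallylic Grignard reagent whose addition to the alpha-alkoxy ketone follows the Cram chelate model (magnesium bridging the carbonyl oxygen and the neighbouring dioxolane oxygen, attack past the alpha hydrogen), which should set the new tertiary carbinol as S beside the S glycerate carbon.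

Step 11
Reactants: 15 (2S,5E,9E)-11-[(tert-butyldiphenylsilyl)oxy]-2-[(4S)-2,2-dimethyl-1,3-dioxolan-4-yl]-6,10-dimethylundeca-5,9-dien-2-ol
Product: 16 (2S,3S,6E,10E)-12-[(tert-butyldiphenylsilyl)oxy]-3,7,11-trimethyldodeca-6,10-diene-1,2,3-triol
Conditions: AcOH/THF/H2O (3:1:1), 45 °C
Reagents that add atoms: none
Why: Acid hydrolysis of the terminal acetonide, which the tert-butyldiphenylsilyl ether and the isolated trisubstituted olefins tolerate.

Step 12
Reactants: 16 (2S,3S,6E,10E)-12-[(tert-butyldiphenylsilyl)oxy]-3,7,11-trimethyldodeca-6,10-diene-1,2,3-triol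
Product: 18 (2S,5E,9E)-11-[(tert-butyldiphenylsilyl)oxy]-6,10-dimethyl-2-[(2S)-oxiran-2-yl]undeca-5,9-dien-2-ol, via primary tosylate 17 (not isolated)
Conditions: TsCl, Bu2SnO (cat.), Et3N, CH2Cl2, 0 °C; then K2CO3, MeOH, 0 °C
Reagents that add atoms: none
Why: Tin-catalysed monosulfonylation picks the primary hydroxyl of the 1,2-diol and the secondary oxygen then closes the oxirane by a 3-exo-tet Williamson displacement at the primary carbon, so the C2–O bond and its configuration are retained, while cold carbonate keeps Payne migration toward the tertiary hydroxyl slow.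

Step 13
Reactants: 18 (2S,5E,9E)-11-[(tert-butyldiphenylsilyl)oxy]-6,10-dimethyl-2-[(2S)-oxiran-2-yl]undeca-5,9-dien-2-ol
Product: 19 (S)-2-[(2S,5E,9E)-11-[(tert-butyldiphenylsilyl)oxy]-6,10-dimethyl-2-[(triethylsilyl)oxy]undeca-5,9-dien-2-yl]oxirane
Conditions: TESOTf, 2,6-lutidine, CH2Cl2, −78 °C
Reagents that add atoms: triethylsilyl trifluoromethanesulfonate, CC[Si](CC)(CC)OS(=O)(=O)C(F)(F)F
Why: A silyl triflate with a hindered pyridine base silylates even a tertiary alcohol at −78 °C faster than it can activate the oxirane, and the resulting ether blocks Payne migration and pyran formation in the next step.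

Step 14
Reactants: 19 (S)-2-[(2S,5E,9E)-11-[(tert-butyldiphenylsilyl)oxy]-6,10-dimethyl-2-[(triethylsilyl)oxy]undeca-5,9-dien-2-yl]oxirane; 20 cyclohexane-1,3-dione
Product: 23 (2S)-2-[(2S,5E,9E)-11-[(tert-butyldiphenylsilyl)oxy]-6,10-dimethyl-2-[(triethylsilyl)oxy]undeca-5,9-dien-2-yl]-3,5,6,7-tetrahydro-1-benzofuran-4(2H)-one, via C-alkylated hydroxy dione 21 (not isolated), via bicyclic hemiketal 22 (not isolated)
Conditions: 20 (3 equiv), KOtBu (1.5 equiv), t-BuOH, 80 °C; then AcOH, PPTS (cat.), PhMe, 70 °C, same flask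
Reagents that add atoms: none
Why: The potassium enolate of the dione, buffered by excess free dione in a protic solvent, attacks the unsubstituted oxirane carbon through its central carbon in an SN2 opening (C3–C3a bond), and after acidification the C2 hydroxyl adds to one of the two equivalent carbonyls and water is lost to give the vinylogous ester (O1–C7a bond). The closest known reaction type is the base-mediated alkylation of cyclic 1,3-diones by terminal epoxides with cyclodehydration to 2-substituted tetrahydrobenzofuranones, the epoxide counterpart of the Feist–Benary furan synthesis. The dihydrofuran ring closes by 5-exo-trig addition of the hydroxyl to the carbonyl carbon followed by dehydration, and no other ring is formed. No stereocentre is created, and C2 keeps the glycerate configuration because the oxirane is opened at CH2 and the ring oxygen is joined to C7a by carbonyl addition, never by displacement at C2. The step needs carbon rather than oxygen alkylation and attack at the terminal carbon only, which the protic medium, the soft carbon terminus and the fully substituted silyloxy carbon next to C2 should secure, while the silyl ether on the tertiary oxygen excludes Payne migration and six-membered closure and the absence of free alkoxide base suppresses silyl transfer.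

Step 15
Reactants: 23 (2S)-2-[(2S,5E,9E)-11-[(tert-butyldiphenylsilyl)oxy]-6,10-dimethyl-2-[(triethylsilyl)oxy]undeca-5,9-dien-2-yl]-3,5,6,7-tetrahydro-1-benzofuran-4(2H)-one
Product: 25 (2S,5R)-2-[(2S,5E,9E)-11-[(tert-butyldiphenylsilyl)oxy]-6,10-dimethyl-2-[(triethylsilyl)oxy]undeca-5,9-dien-2-yl]-5-hydroxy-3,5,6,7-tetrahydro-1-benzofuran-4(2H)-one, via lithium dienolate 24 (not isolated)
Conditions: LiN(i-Pr)2, THF, −78 °C; (+)-(2R,8aS)-(camphorsulfonyl)oxaziridine, −78 to −40 °C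
Reagents that add atoms: (+)-(2R,8aS)-(camphorsulfonyl)oxaziridine, CC1(C)C2CCC13CS(=O)(=O)N4OC34C2
Why: Kinetic deprotonation of the vinylogous ester occurs at the alpha' carbon C5 and the Davis enolate oxidation transfers oxygen to one enolate face under control of the camphor reagent, the remote C2 centre having little influence, with the 5S epimer removable as a diastereomer by chromatography.

Step 16
Reactants: 25 (2S,5R)-2-[(2S,5E,9E)-11-[(tert-butyldiphenylsilyl)oxy]-6,10-dimethyl-2-[(triethylsilyl)oxy]undeca-5,9-dien-2-yl]-5-hydroxy-3,5,6,7-tetrahydro-1-benzofuran-4(2H)-one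
Product: 26 (2S,5R)-2-[(2S,5E,9E)-2,11-dihydroxy-6,10-dimethylundeca-5,9-dien-2-yl]-5-hydroxy-3,5,6,7-tetrahydro-1-benzofuran-4(2H)-one
Conditions: HF·pyridine, pyridine, THF, 0 °C to rt
Reagents that add atoms: none
Why: Fluoride cleavage of both silyl ethers under buffered, mildly acidic conditions that should neither epimerise the alpha-hydroxy ketone nor hydrolyse the vinylogous ester.

Step 17
Reactants: 26 (2S,5R)-2-[(2S,5E,9E)-2,11-dihydroxy-6,10-dimethylundeca-5,9-dien-2-yl]-5-hydroxy-3,5,6,7-tetrahydro-1-benzofuran-4(2H)-one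
Product: 27 (2E,6E,10S)-10-hydroxy-10-[(2S,5R)-5-hydroxy-4-oxo-2,3,4,5,6,7-hexahydro-1-benzofuran-2-yl]-2,6-dimethylundeca-2,6-dienal
Conditions: TEMPO (cat.), PhI(OAc)2, CH2Cl2, rt
Reagents that add atoms: none
Why: Oxoammonium oxidation is selective for the primary allylic alcohol over the secondary and tertiary hydroxyls and stops at the enal.

Step 18
Reactants: 27 (2E,6E,10S)-10-hydroxy-10-[(2S,5R)-5-hydroxy-4-oxo-2,3,4,5,6,7-hexahydro-1-benzofuran-2-yl]-2,6-dimethylundeca-2,6-dienal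
Product: 28 (2E,6E,10S)-10-hydroxy-10-[(2S,5R)-5-hydroxy-4-oxo-2,3,4,5,6,7-hexahydro-1-benzofuran-2-yl]-2,6-dimethylundeca-2,6-dienoic acid
Conditions: NaClO2, NaH2PO4, 2-methyl-2-butene, t-BuOH/H2O, 0 °C to rt
Reagents that add atoms: sodium chlorite, [Na+].[O-]Cl=O
Why: Pinnick oxidation converts the enal to the acid with retention of the E geometry, the alkene scavenger removing hypochlorous acid before it can reach the olefins, the enol ether or the alcohols.

Compound list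

1 | methyl (S)-2,2-dimethyl-1,3-dioxolane-4-carboxylate | COC(=O)[C@@H]1COC(C)(C)O1 | starting material
2 | (S)-N-methoxy-N,2,2-trimethyl-1,3-dioxolane-4-carboxamide | CON(C)C(=O)[C@@H]1COC(C)(C)O1 | intermediate
3 | (S)-1-(2,2-dimethyl-1,3-dioxolan-4-yl)ethan-1-one | CC(=O)[C@@H]1COC(C)(C)O1 | intermediate
4 | geranyl acetate | CC(C)=CCC/C(C)=C/COC(C)=O | starting material
5 | (2E,6E)-8-hydroxy-3,7-dimethylocta-2,6-dien-1-yl acetate | CC(=O)OC/C=C(\C)CC/C=C(\C)CO | intermediate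
6 | (2E,6E)-8-[(tert-butyldiphenylsilyl)oxy]-3,7-dimethylocta-2,6-dien-1-yl acetate | CC(=O)OC/C=C(\C)CC/C=C(\C)CO[Si](c1ccccc1)(c1ccccc1)C(C)(C)C | intermediate
7 | (2E,6E)-8-[(tert-butyldiphenylsilyl)oxy]-3,7-dimethylocta-2,6-dien-1-ol | OC/C=C(\C)CC/C=C(\C)CO[Si](c1ccccc1)(c1ccccc1)C(C)(C)C | intermediate
8 | (2E,6E)-8-[(tert-butyldiphenylsilyl)oxy]-3,7-dimethylocta-2,6-dienal | O=C/C=C(\C)CC/C=C(\C)CO[Si](c1ccccc1)(c1ccccc1)C(C)(C)C | intermediate
9 | tert-butyl{[(2E,6E)-2,6-dimethylnona-2,6,8-trien-1-yl]oxy}diphenylsilane | C=C/C=C(\C)CC/C=C(\C)CO[Si](c1ccccc1)(c1ccccc1)C(C)(C)C | intermediate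
10 | 9-[(3E,7E)-9-[(tert-butyldiphenylsilyl)oxy]-4,8-dimethylnona-3,7-dien-1-yl]-9-borabicyclo[3.3.1]nonane | C1CC2CCCC(C1)B2CC/C=C(\C)CC/C=C(\C)CO[Si](c1ccccc1)(c1ccccc1)C(C)(C)C | intermediate
11 | (3E,7E)-9-[(tert-butyldiphenylsilyl)oxy]-4,8-dimethylnona-3,7-dien-1-ol | OCC/C=C(\C)CC/C=C(\C)CO[Si](c1ccccc1)(c1ccccc1)C(C)(C)C | intermediate
12 | tert-butyl{[(2E,6E)-9-iodo-2,6-dimethylnona-2,6-dien-1-yl]oxy}diphenylsilane | ICC/C=C(\C)CC/C=C(\C)CO[Si](c1ccccc1)(c1ccccc1)C(C)(C)C | intermediate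
13 | [(3E,7E)-9-[(tert-butyldiphenylsilyl)oxy]-4,8-dimethylnona-3,7-dien-1-yl]lithium | [Li]CC/C=C(\C)CC/C=C(\C)CO[Si](c1ccccc1)(c1ccccc1)C(C)(C)C | intermediate
14 | [(3E,7E)-9-[(tert-butyldiphenylsilyl)oxy]-4,8-dimethylnona-3,7-dien-1-yl]magnesium bromide | Br[Mg]CC/C=C(\C)CC/C=C(\C)CO[Si](c1ccccc1)(c1ccccc1)C(C)(C)C | intermediate
15 | (2S,5E,9E)-11-[(tert-butyldiphenylsilyl)oxy]-2-[(4S)-2,2-dimethyl-1,3-dioxolan-4-yl]-6,10-dimethylundeca-5,9-dien-2-ol | C/C(=C\CC[C@](C)(O)[C@@H]1COC(C)(C)O1)CC/C=C(\C)CO[Si](c1ccccc1)(c1ccccc1)C(C)(C)C | intermediate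
16 | (2S,3S,6E,10E)-12-[(tert-butyldiphenylsilyl)oxy]-3,7,11-trimethyldodeca-6,10-diene-1,2,3-triol | C/C(=C\CC[C@](C)(O)[C@@H](O)CO)CC/C=C(\C)CO[Si](c1ccccc1)(c1ccccc1)C(C)(C)C | intermediate
17 | (2S,3S,6E,10E)-12-[(tert-butyldiphenylsilyl)oxy]-2,3-dihydroxy-3,7,11-trimethyldodeca-6,10-dien-1-yl 4-methylbenzenesulfonate | C/C(=C\CC[C@](C)(O)[C@@H](O)COS(=O)(=O)c1ccc(C)cc1)CC/C=C(\C)CO[Si](c1ccccc1)(c1ccccc1)C(C)(C)C | intermediate
18 | (2S,5E,9E)-11-[(tert-butyldiphenylsilyl)oxy]-6,10-dimethyl-2-[(2S)-oxiran-2-yl]undeca-5,9-dien-2-ol | C/C(=C\CC[C@](C)(O)[C@@H]1CO1)CC/C=C(\C)CO[Si](c1ccccc1)(c1ccccc1)C(C)(C)C | intermediate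
19 | (S)-2-[(2S,5E,9E)-11-[(tert-butyldiphenylsilyl)oxy]-6,10-dimethyl-2-[(triethylsilyl)oxy]undeca-5,9-dien-2-yl]oxirane | C/C(=C\CC[C@](C)(O[Si](CC)(CC)CC)[C@@H]1CO1)CC/C=C(\C)CO[Si](c1ccccc1)(c1ccccc1)C(C)(C)C | intermediate
20 | cyclohexane-1,3-dione | O=C1CCCC(=O)C1 | starting material
21 | 2-[(2S,3S,6E,10E)-12-[(tert-butyldiphenylsilyl)oxy]-2-hydroxy-3,7,11-trimethyl-3-[(triethylsilyl)oxy]dodeca-6,10-dien-1-yl]-3-hydroxycyclohex-2-en-1-one (enol form of the 2-alkylated dione) | C/C(=C\CC[C@](C)(O[Si](CC)(CC)CC)[C@@H](O)CC1=C(O)CCCC1=O)CC/C=C(\C)CO[Si](c1ccccc1)(c1ccccc1)C(C)(C)C | intermediate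
22 | (2S)-2-[(2S,5E,9E)-11-[(tert-butyldiphenylsilyl)oxy]-6,10-dimethyl-2-[(triethylsilyl)oxy]undeca-5,9-dien-2-yl]-7a-hydroxyhexahydro-1-benzofuran-4(2H)-one (epimers at C3a and C7a) | C/C(=C\CC[C@](C)(O[Si](CC)(CC)CC)[C@@H]1CC2C(=O)CCCC2(O)O1)CC/C=C(\C)CO[Si](c1ccccc1)(c1ccccc1)C(C)(C)C | intermediate
23 | (2S)-2-[(2S,5E,9E)-11-[(tert-butyldiphenylsilyl)oxy]-6,10-dimethyl-2-[(triethylsilyl)oxy]undeca-5,9-dien-2-yl]-3,5,6,7-tetrahydro-1-benzofuran-4(2H)-one | C/C(=C\CC[C@](C)(O[Si](CC)(CC)CC)[C@@H]1CC2=C(CCCC2=O)O1)CC/C=C(\C)CO[Si](c1ccccc1)(c1ccccc1)C(C)(C)C | intermediate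
24 | lithium 4-enolate of 23 (C4–O–Li, C4=C5, C3a=C7a) | C/C(=C\CC[C@](C)(O[Si](CC)(CC)CC)[C@@H]1CC2=C(CCC=C2O[Li])O1)CC/C=C(\C)CO[Si](c1ccccc1)(c1ccccc1)C(C)(C)C | intermediate
25 | (2S,5R)-2-[(2S,5E,9E)-11-[(tert-butyldiphenylsilyl)oxy]-6,10-dimethyl-2-[(triethylsilyl)oxy]undeca-5,9-dien-2-yl]-5-hydroxy-3,5,6,7-tetrahydro-1-benzofuran-4(2H)-one | C/C(=C\CC[C@](C)(O[Si](CC)(CC)CC)[C@@H]1CC2=C(CC[C@@H](O)C2=O)O1)CC/C=C(\C)CO[Si](c1ccccc1)(c1ccccc1)C(C)(C)C | intermediate
26 | (2S,5R)-2-[(2S,5E,9E)-2,11-dihydroxy-6,10-dimethylundeca-5,9-dien-2-yl]-5-hydroxy-3,5,6,7-tetrahydro-1-benzofuran-4(2H)-one | C/C(=C\CC[C@](C)(O)[C@@H]1CC2=C(CC[C@@H](O)C2=O)O1)CC/C=C(\C)CO | intermediate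
27 | (2E,6E,10S)-10-hydroxy-10-[(2S,5R)-5-hydroxy-4-oxo-2,3,4,5,6,7-hexahydro-1-benzofuran-2-yl]-2,6-dimethylundeca-2,6-dienal | C/C(=C\CC[C@](C)(O)[C@@H]1CC2=C(CC[C@@H](O)C2=O)O1)CC/C=C(\C)C=O | intermediate
28 | (2E,6E,10S)-10-hydroxy-10-[(2S,5R)-5-hydroxy-4-oxo-2,3,4,5,6,7-hexahydro-1-benzofuran-2-yl]-2,6-dimethylundeca-2,6-dienoic acid (CNP0117600.1) | C/C(=C\CC[C@](C)(O)[C@@H]1CC2=C(CC[C@@H](O)C2=O)O1)CC/C=C(\C)C(=O)O | target

Total step count: 18. Longest linear sequence: 16 steps (steps 3 to 18, from geranyl acetate 4); the ketone branch (steps 1 and 2) joins at step 10.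

Steps most likely to fail

1. Step 14 (annulation). The weakly nucleophilic dione enolate may open the hindered oxirane too slowly, may alkylate through oxygen, or the triethylsilyl group may move to the new alkoxide during prolonged heating. The fallback sets out from 19 and returns at 23, replacing the dione by a masked, carbon-only nucleophile. Commercial 1,5-dimethoxycyclohexa-1,4-diene is deprotonated (t-BuLi, THF, −78 °C) to (2,6-dimethoxycyclohexa-2,5-dien-1-yl)lithium F1. With BF3·OEt2 at −78 °C this should open 19 at CH2 to give (2S,3S,6E,10E)-12-[(tert-butyldiphenylsilyl)oxy]-1-(2,6-dimethoxycyclohexa-2,5-dien-1-yl)-3,7,11-trimethyl-3-[(triethylsilyl)oxy]dodeca-6,10-dien-2-ol F2. Mild acid (oxalic acid, THF/H2O, then PPTS, PhMe) hydrolyses both enol ethers, and the hydroxy dione 21 so released cyclodehydrates through 22 to 23.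

2. Step 15 (C5 hydroxylation). Facial discrimination by the reagent on a secondary cyclic enolate may be insufficient, so that the oxygen is delivered to both faces. The fallback sets out from 23 and returns at 25, making both epimers converge. Enolate 24 is oxidised with racemic 3-phenyl-2-(phenylsulfonyl)oxaziridine to give 25 together with (2S,5S)-2-[(2S,5E,9E)-11-[(tert-butyldiphenylsilyl)oxy]-6,10-dimethyl-2-[(triethylsilyl)oxy]undeca-5,9-dien-2-yl]-5-hydroxy-3,5,6,7-tetrahydro-1-benzofuran-4(2H)-one F3, and the diastereomers are separated. Mitsunobu esterification of F3 (4-nitrobenzoic acid, PPh3, DIAD, THF, 0 °C) inverts C5 and gives (2S,5R)-2-[(2S,5E,9E)-11-[(tert-butyldiphenylsilyl)oxy]-6,10-dimethyl-2-[(triethylsilyl)oxy]undeca-5,9-dien-2-yl]-4-oxo-2,3,4,5,6,7-hexahydro-1-benzofuran-5-yl 4-nitrobenzoate F4. Brief methanolysis (K2CO3, MeOH, 0 °C) returns 25.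

3. Step 10 (fragment union). The basic chain organometallic may deprotonate the methyl ketone, or chelate control may erode with the long nucleophile. The fallback sets out from 12 and returns at 19. It inverts the order of bond formation, so that the stereo-determining addition uses small MeMgBr, and corrects C2 by an invertive ring closure.
   - Methyl (R)-2,2-dimethyl-1,3-dioxolane-4-carboxylate F5 (purchased) is converted as in step 1 into (R)-N-methoxy-N,2,2-trimethyl-1,3-dioxolane-4-carboxamide F6.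
   - Organolithium 13, made from 12 as in step 10, acylates F6 to give (4E,8E)-10-[(tert-butyldiphenylsilyl)oxy]-1-[(4R)-2,2-dimethyl-1,3-dioxolan-4-yl]-5,9-dimethyldeca-4,8-dien-1-one F7.
   - Chelate-controlled addition of MeMgBr (THF, −78 °C), past the alpha hydrogen of the R ketone, should give (2S,5E,9E)-11-[(tert-butyldiphenylsilyl)oxy]-2-[(4R)-2,2-dimethyl-1,3-dioxolan-4-yl]-6,10-dimethylundeca-5,9-dien-2-ol F8.
   - Acetonide hydrolysis as in step 11 gives (2R,3S,6E,10E)-12-[(tert-butyldiphenylsilyl)oxy]-3,7,11-trimethyldodeca-6,10-diene-1,2,3-triol F9.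
   - Selective benzoylation of the primary hydroxyl (BzCl, 2,4,6-collidine, CH2Cl2, −78 to 0 °C) gives (2R,3S,6E,10E)-12-[(tert-butyldiphenylsilyl)oxy]-2,3-dihydroxy-3,7,11-trimethyldodeca-6,10-dien-1-yl benzoate F10.
   - Mesylation of the secondary hydroxyl (MsCl, Et3N, CH2Cl2, 0 °C) gives (2R,3S,6E,10E)-12-[(tert-butyldiphenylsilyl)oxy]-3-hydroxy-3,7,11-trimethyl-2-[(methylsulfonyl)oxy]dodeca-6,10-dien-1-yl benzoate F11.
   - Silylation as in step 13 gives (2R,3S,6E,10E)-12-[(tert-butyldiphenylsilyl)oxy]-3,7,11-trimethyl-2-[(methylsulfonyl)oxy]-3-[(triethylsilyl)oxy]dodeca-6,10-dien-1-yl benzoate F12.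
   - K2CO3 in MeOH removes the benzoate, and the primary alkoxide displaces the mesylate with inversion at C2, which gives 19.

Further compounds

F1 | step 14 | (2,6-dimethoxycyclohexa-2,5-dien-1-yl)lithium | [Li]C1C(OC)=CCC=C1OC
F2 | step 14 | (2S,3S,6E,10E)-12-[(tert-butyldiphenylsilyl)oxy]-1-(2,6-dimethoxycyclohexa-2,5-dien-1-yl)-3,7,11-trimethyl-3-[(triethylsilyl)oxy]dodeca-6,10-dien-2-ol | C/C(=C\CC[C@](C)(O[Si](CC)(CC)CC)[C@@H](O)CC1C(OC)=CCC=C1OC)CC/C=C(\C)CO[Si](c1ccccc1)(c1ccccc1)C(C)(C)C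
F3 | step 15 | (2S,5S)-2-[(2S,5E,9E)-11-[(tert-butyldiphenylsilyl)oxy]-6,10-dimethyl-2-[(triethylsilyl)oxy]undeca-5,9-dien-2-yl]-5-hydroxy-3,5,6,7-tetrahydro-1-benzofuran-4(2H)-one | C/C(=C\CC[C@](C)(O[Si](CC)(CC)CC)[C@@H]1CC2=C(CC[C@H](O)C2=O)O1)CC/C=C(\C)CO[Si](c1ccccc1)(c1ccccc1)C(C)(C)C
F4 | step 15 | (2S,5R)-2-[(2S,5E,9E)-11-[(tert-butyldiphenylsilyl)oxy]-6,10-dimethyl-2-[(triethylsilyl)oxy]undeca-5,9-dien-2-yl]-4-oxo-2,3,4,5,6,7-hexahydro-1-benzofuran-5-yl 4-nitrobenzoate | C/C(=C\CC[C@](C)(O[Si](CC)(CC)CC)[C@@H]1CC2=C(CC[C@@H](OC(=O)c3ccc(cc3)[N+](=O)[O-])C2=O)O1)CC/C=C(\C)CO[Si](c1ccccc1)(c1ccccc1)C(C)(C)C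
F5 | step 10 | methyl (R)-2,2-dimethyl-1,3-dioxolane-4-carboxylate (purchased) | COC(=O)[C@H]1COC(C)(C)O1
F6 | step 10 | (R)-N-methoxy-N,2,2-trimethyl-1,3-dioxolane-4-carboxamide | CON(C)C(=O)[C@H]1COC(C)(C)O1
F7 | step 10 | (4E,8E)-10-[(tert-butyldiphenylsilyl)oxy]-1-[(4R)-2,2-dimethyl-1,3-dioxolan-4-yl]-5,9-dimethyldeca-4,8-dien-1-one | C/C(=C\CCC(=O)[C@H]1COC(C)(C)O1)CC/C=C(\C)CO[Si](c1ccccc1)(c1ccccc1)C(C)(C)C
F8 | step 10 | (2S,5E,9E)-11-[(tert-butyldiphenylsilyl)oxy]-2-[(4R)-2,2-dimethyl-1,3-dioxolan-4-yl]-6,10-dimethylundeca-5,9-dien-2-ol | C/C(=C\CC[C@](C)(O)[C@H]1COC(C)(C)O1)CC/C=C(\C)CO[Si](c1ccccc1)(c1ccccc1)C(C)(C)C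
F9 | step 10 | (2R,3S,6E,10E)-12-[(tert-butyldiphenylsilyl)oxy]-3,7,11-trimethyldodeca-6,10-diene-1,2,3-triol | C/C(=C\CC[C@](C)(O)[C@H](O)CO)CC/C=C(\C)CO[Si](c1ccccc1)(c1ccccc1)C(C)(C)C
F10 | step 10 | (2R,3S,6E,10E)-12-[(tert-butyldiphenylsilyl)oxy]-2,3-dihydroxy-3,7,11-trimethyldodeca-6,10-dien-1-yl benzoate | C/C(=C\CC[C@](C)(O)[C@H](O)COC(=O)c1ccccc1)CC/C=C(\C)CO[Si](c1ccccc1)(c1ccccc1)C(C)(C)C
F11 | step 10 | (2R,3S,6E,10E)-12-[(tert-butyldiphenylsilyl)oxy]-3-hydroxy-3,7,11-trimethyl-2-[(methylsulfonyl)oxy]dodeca-6,10-dien-1-yl benzoate | C/C(=C\CC[C@](C)(O)[C@H](OS(C)(=O)=O)COC(=O)c1ccccc1)CC/C=C(\C)CO[Si](c1ccccc1)(c1ccccc1)C(C)(C)C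
F12 | step 10 | (2R,3S,6E,10E)-12-[(tert-butyldiphenylsilyl)oxy]-3,7,11-trimethyl-2-[(methylsulfonyl)oxy]-3-[(triethylsilyl)oxy]dodeca-6,10-dien-1-yl benzoate | C/C(=C\CC[C@](C)(O[Si](CC)(CC)CC)[C@H](OS(C)(=O)=O)COC(=O)c1ccccc1)CC/C=C(\C)CO[Si](c1ccccc1)(c1ccccc1)C(C)(C)C
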